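**Retrosynthetic overview**
1. Target 23 comes from bis-silyl ether 22 by global desilylation. 22 is cut at C4–C5 into 2-alkyne 7 and aldehyde 21; one Ni(0)/chiral NHC/silane reductive coupling forms this bond, the (5R) centre and the (3E) olefin.
2. Alkyne 7 (furan + C1–C4) comes from furan-3-carbaldehyde 1 and propargyl bromide 2: Cr-catalysed asymmetric propargylation sets (1S), then O-TBS protection and C-methylation.
3. Aldehyde 21 (C5–C16) comes from homofarnesol 20, made by a Pd-catalysed Negishi sp3–sp2 coupling (C8–C9) of the zinc reagent from iodide 13 with vinyl iodide 17.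
4. Iodide 13 comes from 5-bromo-2-methylpent-2-ene 8 (acetylide alkylation, Zr-catalysed methylalumination/ethylene oxide, iodination). Vinyl iodide 17 comes from pent-3-yn-1-ol 14 (TBS protection, hydrozirconation/iodination).
5. No ring is formed: the furan is carried intact from 1 and the rest of the molecule is acyclic.

Assumption: in steps 1 and 12 the ligand antipode is the one that adds to the Si face of the aldehyde (checked by Mosher analysis on a test run; the mirror-image ligand is used if the sense is opposite).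

**Route**

Step 1
Reactants: 1 furan-3-carbaldehyde; 2 3-bromoprop-1-yne
Product: 4 (S)-1-(furan-3-yl)but-3-yn-1-ol, via TMS ether 3 (not isolated)
Conditions: CrCl2 (10 mol %), chiral 1,8-bis(4-isopropyloxazolin-2-yl)-3,6-diphenylcarbazole ligand (12 mol %, Si-face-selective antipode), Mn, TMSCl, i-Pr2NEt (30 mol %), THF, rt; then K2CO3, MeOH
Reagents that add atoms: none
Why: Catalytic asymmetric Nozaki–Hiyama propargylation: the allenyl–Cr(III) species adds SE2' to the aldehyde inside the tridentate ligand pocket, Si-face attack sets (1S), and Mn/TMSCl turn the chromium over.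

Step 2
Reactants: 4 (S)-1-(furan-3-yl)but-3-yn-1-ol
Product: 5 (S)-tert-butyl{[1-(furan-3-yl)but-3-yn-1-yl]oxy}dimethylsilane
Conditions: TBSCl, imidazole, DMF, rt
Reagents that add atoms: tert-butyldimethylsilyl chloride CC(C)(C)[Si](C)(C)Cl
Why: Standard silylation of a secondary alcohol; the TBS ether protects the acid-sensitive furyl carbinol through the organometallic steps.

Step 3
Reactants: 5 (S)-tert-butyl{[1-(furan-3-yl)but-3-yn-1-yl]oxy}dimethylsilane
Product: 7 (S)-tert-butyl{[1-(furan-3-yl)pent-3-yn-1-yl]oxy}dimethylsilane, via lithium acetylide 6 (not isolated)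
Conditions: n-BuLi (1.05 equiv), THF, −78 °C; MeI, −78 °C to rt
Reagents that add atoms: iodomethane CI
Why: Acetylide alkylation; the terminal alkyne C–H is far more acidic than the furan C2–H, so only the acetylide forms and is methylated, and C1 is untouched.

Step 4
Reactants: 8 5-bromo-2-methylpent-2-ene
Product: 9 6-methylhept-5-en-1-yne
Conditions: LiC≡CH·ethylenediamine, DMSO, 10 °C to rt
Reagents that add atoms: lithium acetylide ethylenediamine complex [Li+].[C-]#C.NCCN
Why: SN2 alkylation of lithium acetylide by an unhindered primary bromide in DMSO.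

Step 5
Reactants: 9 6-methylhept-5-en-1-yne
Product: 12 (E)-4,8-dimethylnona-3,7-dien-1-ol, via alkenylalane 10 (not isolated), via lithium alanate 11 (not isolated)
Conditions: Me3Al (2 equiv), Cp2ZrCl2 (20 mol %), CH2Cl2, rt; evaporate; n-BuLi, THF/hexane, 0 °C; ethylene oxide, −78 °C to rt; aqueous work-up
Reagents that add atoms: trimethylaluminium C[Al](C)C; ethylene oxide C1CO1
Why: Negishi Zr-catalysed syn-methylalumination puts Me on the internal carbon and Al on the terminus (E ≥ 98 %), and the alanate opens ethylene oxide with retention of olefin geometry.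

Step 6
Reactants: 12 (E)-4,8-dimethylnona-3,7-dien-1-ol
Product: 13 (E)-1-iodo-4,8-dimethylnona-3,7-diene
Conditions: I2, PPh3, imidazole, CH2Cl2, 0 °C
Reagents that add atoms: iodine II
Why: Appel-type (Garegg–Samuelsson) iodination of a primary alcohol; the trisubstituted olefins are inert under the buffered conditions.

Step 7
Reactants: 14 pent-3-yn-1-ol
Product: 15 tert-butyldimethyl(pent-3-yn-1-yloxy)silane
Conditions: TBSCl, imidazole, DMF, rt
Reagents that add atoms: tert-butyldimethylsilyl chloride CC(C)(C)[Si](C)(C)Cl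
Why: Standard silylation; the free hydroxyl would otherwise consume and misdirect the Schwartz reagent.

Step 8
Reactants: 15 tert-butyldimethyl(pent-3-yn-1-yloxy)silane
Product: 17 (E)-tert-butyl[(4-iodopent-3-en-1-yl)oxy]dimethylsilane, via alkenylzirconocene chloride 16 (not isolated)
Conditions: Cp2Zr(H)Cl (2.2 equiv), THF, 50 °C, 1 h; then I2, THF, 0 °C
Reagents that add atoms: iodine II
Why: Schwartz hydrozirconation is a syn addition that, under thermodynamic control (excess reagent, warming), places Zr on the less hindered methyl-bearing carbon; iodinolysis with retention gives the (E)-2-iodo-2-alkene.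

Step 9
Reactants: 13 (E)-1-iodo-4,8-dimethylnona-3,7-diene; 17 (E)-tert-butyl[(4-iodopent-3-en-1-yl)oxy]dimethylsilane
Product: 19 tert-butyldimethyl{[(3E,7E)-4,8,12-trimethyltrideca-3,7,11-trien-1-yl]oxy}silane, via alkylzinc iodide 18 (not isolated)
Conditions: 13, Zn dust, LiCl, THF, 40 °C; then 17, Pd(dppf)Cl2 (5 mol %), THF, rt to 40 °C
Reagents that add atoms: none
Why: Negishi sp3–sp2 cross-coupling: the primary alkylzinc couples with the alkenyl iodide with retention of geometry, forming C8–C9, and the wide-bite-angle dppf ligand suppresses β-hydride elimination.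

Step 10
Reactants: 19 tert-butyldimethyl{[(3E,7E)-4,8,12-trimethyltrideca-3,7,11-trien-1-yl]oxy}silane
Product: 20 (3E,7E)-4,8,12-trimethyltrideca-3,7,11-trien-1-ol
Conditions: TBAF, THF, 0 °C to rt
Reagents that add atoms: none
Why: Fluoride-driven cleavage of the primary TBS ether; nothing else in the molecule reacts.

Step 11
Reactants: 20 (3E,7E)-4,8,12-trimethyltrideca-3,7,11-trien-1-ol
Product: 21 (3E,7E)-4,8,12-trimethyltrideca-3,7,11-trienal
Conditions: Dess–Martin periodinane, pyridine, CH2Cl2, 0 °C; short silica plug, used at once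
Reagents that add atoms: none
Why: Dess–Martin oxidation under buffered, non-basic conditions gives the β,γ-unsaturated aldehyde without migration of the C3=C4 olefin into conjugation.

Step 12
Reactants: 7 (S)-tert-butyl{[1-(furan-3-yl)pent-3-yn-1-yl]oxy}dimethylsilane; 21 (3E,7E)-4,8,12-trimethyltrideca-3,7,11-trienal
Product: 22 tert-butyl{[(1S,3E,5R,7E,11E)-1-(furan-3-yl)-4,8,12,16-tetramethyl-5-(triethylsilyloxy)heptadeca-3,7,11,15-tetraen-1-yl]oxy}dimethylsilane
Conditions: Ni(cod)2 (10 mol %), 1,3-bis(2-isopropylphenyl)-4,5-diphenylimidazolinium BF4 (10 mol %, Si-face-selective antipode), KOt-Bu (10 mol %), Et3SiH (2 equiv), THF, rt, 21 added over 2 h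
Reagents that add atoms: triethylsilane CC[SiH](CC)CC
Why: Proposed new method: Ni(0)–NHC binds 7 and 21 and undergoes oxidative cyclisation to an oxanickelacyclopentene in which the C–C bond forms at the less hindered methyl-bearing alkyne carbon (the branched CH2CH(OTBS)furyl arm sits next to Ni, away from the aldehyde chain), while the C2-symmetric NHC exposes the Si face of the aldehyde and so sets (5R); Si–H σ-bond metathesis and C–H reductive elimination then deliver H and C5 syn across the alkyne, giving the (3E) olefin and the O-TES ether; the closest known reaction type is the Ni(0)/NHC/silane aldehyde–alkyne reductive coupling (Montgomery type), not yet shown with catalyst-controlled regio- and enantioselectivity for a methyl/branched-alkyl 2-alkyne and a skipped (β,γ-unsaturated) aldehyde.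

Step 13
Reactants: 22 tert-butyl{[(1S,3E,5R,7E,11E)-1-(furan-3-yl)-4,8,12,16-tetramethyl-5-(triethylsilyloxy)heptadeca-3,7,11,15-tetraen-1-yl]oxy}dimethylsilane
Product: 23 (1S,3E,5R,7E,11E)-1-(furan-3-yl)-4,8,12,16-tetramethylheptadeca-3,7,11,15-tetraene-1,5-diol
Conditions: TBAF (3 equiv), THF, 0 °C to rt
Reagents that add atoms: none
Why: Fluoride removes both the TES and the TBS ether under non-acidic conditions, so the furyl and allylic carbinols are released without ionisation or epimerisation.

**Compound list**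
1 | furan-3-carbaldehyde | O=Cc1ccoc1 | starting material
2 | 3-bromoprop-1-yne (propargyl bromide) | C#CCBr | starting material
3 | (S)-{[1-(furan-3-yl)but-3-yn-1-yl]oxy}trimethylsilane | C#CC[C@H](O[Si](C)(C)C)c1ccoc1 | intermediate (not isolated)
4 | (S)-1-(furan-3-yl)but-3-yn-1-ol | C#CC[C@H](O)c1ccoc1 | intermediate
5 | (S)-tert-butyl{[1-(furan-3-yl)but-3-yn-1-yl]oxy}dimethylsilane | C#CC[C@H](O[Si](C)(C)C(C)(C)C)c1ccoc1 | intermediate
6 | lithium acetylide of 5, [(S)-4-(tert-butyldimethylsilyloxy)-4-(furan-3-yl)but-1-yn-1-yl]lithium | [Li]C#CC[C@H](O[Si](C)(C)C(C)(C)C)c1ccoc1 | intermediate (not isolated)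
7 | (S)-tert-butyl{[1-(furan-3-yl)pent-3-yn-1-yl]oxy}dimethylsilane | CC#CC[C@H](O[Si](C)(C)C(C)(C)C)c1ccoc1 | intermediate
8 | 5-bromo-2-methylpent-2-ene | CC(C)=CCCBr | starting material
9 | 6-methylhept-5-en-1-yne | CC(C)=CCCC#C | intermediate
10 | [(E)-2,6-dimethylhepta-1,5-dien-1-yl]dimethylalane | CC(C)=CCC/C(C)=C/[Al](C)C | intermediate (not isolated)
11 | lithium butyl[(E)-2,6-dimethylhepta-1,5-dien-1-yl]dimethylaluminate | CC(C)=CCC/C(C)=C/[Al-](C)(C)CCCC.[Li+] | intermediate (not isolated)
12 | (E)-4,8-dimethylnona-3,7-dien-1-ol (homogeraniol) | CC(C)=CCC/C(C)=C/CCO | intermediate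
13 | (E)-1-iodo-4,8-dimethylnona-3,7-diene | CC(C)=CCC/C(C)=C/CCI | intermediate
14 | pent-3-yn-1-ol | CC#CCCO | starting material
15 | tert-butyldimethyl(pent-3-yn-1-yloxy)silane | CC#CCCO[Si](C)(C)C(C)(C)C | intermediate
16 | chlorobis(cyclopentadienyl)[(E)-5-(tert-butyldimethylsilyloxy)pent-2-en-2-yl]zirconium | C/C(=C\CCO[Si](C)(C)C(C)(C)C)[Zr](Cl)(C1C=CC=C1)C1C=CC=C1 | intermediate (not isolated)
17 | (E)-tert-butyl[(4-iodopent-3-en-1-yl)oxy]dimethylsilane | C/C(I)=C\CCO[Si](C)(C)C(C)(C)C | intermediate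
18 | [(E)-4,8-dimethylnona-3,7-dien-1-yl]zinc iodide | CC(C)=CCC/C(C)=C/CC[Zn]I | intermediate (not isolated)
19 | tert-butyldimethyl{[(3E,7E)-4,8,12-trimethyltrideca-3,7,11-trien-1-yl]oxy}silane | CC(C)=CCC/C(C)=C/CC/C(C)=C/CCO[Si](C)(C)C(C)(C)C | intermediate
20 | (3E,7E)-4,8,12-trimethyltrideca-3,7,11-trien-1-ol (homofarnesol) | CC(C)=CCC/C(C)=C/CC/C(C)=C/CCO | intermediate
21 | (3E,7E)-4,8,12-trimethyltrideca-3,7,11-trienal | CC(C)=CCC/C(C)=C/CC/C(C)=C/CC=O | intermediate
22 | tert-butyl{[(1S,3E,5R,7E,11E)-1-(furan-3-yl)-4,8,12,16-tetramethyl-5-(triethylsilyloxy)heptadeca-3,7,11,15-tetraen-1-yl]oxy}dimethylsilane | CC(C)=CCC/C(C)=C/CC/C(C)=C/C[C@@H](O[Si](CC)(CC)CC)/C(C)=C/C[C@H](O[Si](C)(C)C(C)(C)C)c1ccoc1 | intermediate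
23 | (1S,3E,5R,7E,11E)-1-(furan-3-yl)-4,8,12,16-tetramethylheptadeca-3,7,11,15-tetraene-1,5-diol | CC(C)=CCC/C(C)=C/CC/C(C)=C/C[C@@H](O)/C(C)=C/C[C@H](O)c1ccoc1 | target

**Step count**
Total steps: 13. Longest linear sequence: 8 (steps 4, 5, 6, 9, 10, 11, 12, 13, from 8 to 23).

**Steps most likely to fail and their fallbacks**

Step 12 (the proposed new coupling). The risks are regiochemistry at the alkyne (methyl versus CH2R terminus) and the level of enantiocontrol at C5. The fallback uses known chemistry and sets out from 7. Hydrozirconation with Cp2Zr(H)Cl (THF, 50 °C) gives chlorobis(cyclopentadienyl)[(S,E)-5-(tert-butyldimethylsilyloxy)-5-(furan-3-yl)pent-2-en-2-yl]zirconium F1, and iodinolysis gives (S,E)-tert-butyl{[1-(furan-3-yl)-4-iodopent-3-en-1-yl]oxy}dimethylsilane F2. An asymmetric Ni/Cr Nozaki–Hiyama–Kishi coupling of F2 with aldehyde 21 (CrCl2, catalytic NiCl2, Kishi-type chiral sulfonamide ligand, Et3N, THF/MeCN) then gives (1S,3E,5R,7E,11E)-1-(tert-butyldimethylsilyloxy)-1-(furan-3-yl)-4,8,12,16-tetramethylheptadeca-3,7,11,15-tetraen-5-ol F3. TBAF as in step 13 removes the TBS group, and the fallback comes back to the route at 23.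

Step 8 (hydrozirconation regiochemistry, roughly 9:1 expected for methyl versus an unbranched CH2 arm, with a regioisomer that is hard to remove). The fallback sets out from 13 and replaces the linchpin with an iterative carboalumination. Iodide 13 is alkylated with lithium acetylide·ethylenediamine in DMSO to give (E)-6,10-dimethylundeca-5,9-dien-1-yne F4. Zr-catalysed methylalumination (Me3Al, Cp2ZrCl2) gives [(1E,5E)-2,6,10-trimethylundeca-1,5,9-trien-1-yl]dimethylalane F5, n-BuLi converts it into lithium butyl[(1E,5E)-2,6,10-trimethylundeca-1,5,9-trien-1-yl]dimethylaluminate F6, and ethylene oxide then gives homofarnesol. The fallback comes back to the route at 20 and bypasses steps 7–10.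

Step 1 (enantioselectivity of the catalytic propargylation on a heteroaryl aldehyde). The fallback sets out from 1 and 2 and uses resolution instead of asymmetric catalysis. A zinc Barbier reaction (Zn, THF/aqueous NH4Cl) gives rac-1-(furan-3-yl)but-3-yn-1-ol F7. Lipase-catalysed kinetic resolution (CAL-B, vinyl acetate, MTBE) acylates the R enantiomer to (R)-1-(furan-3-yl)but-3-yn-1-yl acetate F8, which is separated by chromatography. The unreacted (S)-alcohol is the point where the fallback comes back to the route, at 4.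

**Further compounds**
F1 | step 12 | chlorobis(cyclopentadienyl)[(S,E)-5-(tert-butyldimethylsilyloxy)-5-(furan-3-yl)pent-2-en-2-yl]zirconium | C/C(=C\C[C@H](O[Si](C)(C)C(C)(C)C)c1ccoc1)[Zr](Cl)(C1C=CC=C1)C1C=CC=C1
F2 | step 12 | (S,E)-tert-butyl{[1-(furan-3-yl)-4-iodopent-3-en-1-yl]oxy}dimethylsilane | C/C(I)=C\C[C@H](O[Si](C)(C)C(C)(C)C)c1ccoc1
F3 | step 12 | (1S,3E,5R,7E,11E)-1-(tert-butyldimethylsilyloxy)-1-(furan-3-yl)-4,8,12,16-tetramethylheptadeca-3,7,11,15-tetraen-5-ol | CC(C)=CCC/C(C)=C/CC/C(C)=C/C[C@@H](O)/C(C)=C/C[C@H](O[Si](C)(C)C(C)(C)C)c1ccoc1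
F4 | step 8 | (E)-6,10-dimethylundeca-5,9-dien-1-yne | CC(C)=CCC/C(C)=C/CCC#C
F5 | step 8 | [(1E,5E)-2,6,10-trimethylundeca-1,5,9-trien-1-yl]dimethylalane | CC(C)=CCC/C(C)=C/CC/C(C)=C/[Al](C)C
F6 | step 8 | lithium butyl[(1E,5E)-2,6,10-trimethylundeca-1,5,9-trien-1-yl]dimethylaluminate | CC(C)=CCC/C(C)=C/CC/C(C)=C/[Al-](C)(C)CCCC.[Li+]
F7 | step 1 | rac-1-(furan-3-yl)but-3-yn-1-ol | C#CCC(O)c1ccoc1
F8 | step 1 | (R)-1-(furan-3-yl)but-3-yn-1-yl acetate | C#CC[C@@H](OC(C)=O)c1ccoc1
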